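**Retrosynthetic overview**

1. Sclerketide B (22) comes from azaphilone alcohol 20 by O7 propionylation and electrophilic chlorination at C5.
2. 20 comes from keto aldehyde 18 by enzymatic hydroxylative dearomatisation of ring A at C7; the pyran (ring B) then re-closes on its own through O2–C1.
3. 18 comes from isocoumarin 16 by reduction of the C1 lactone carbonyl and removal of the two MOM groups.
4. The strategy rests on this feature: ring B (C1, O2, C3, C4, C4a, C8a) is fused to ring A (C4a, C5, C6, C7, C8, C8a) so that C1 sits on C8a and C4 on the adjacent C4a, while the other neighbour of C8a (C8) carries oxygen. This is a benzoic acid (carboxyl carbon = C1, carboxyl oxygen = O2) with exactly one free ortho C–H (C4a). Ring B is cut at C4–C4a and O2–C3 into acid 14 and the acylmethyl unit C4–C3 with its side chain, supplied as sulfoxonium ylide 11.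
5. 11 comes from (S)-2-methylbutan-1-ol (source of C13) by two Wittig homologations. Ring order: ring A is bought, ring B is closed in step 8, and ring A is dearomatised with ring B re-formed in step 10.

Key step: step 8

**Remarks and assumptions**

- Azaphilone numbering is used: C1, O2, C3, C4, C4a, C5, C6, C7, C8, C8a, with side chain C9–C15 and its stereocentre at C13.
- The flavin-dependent monooxygenase is assumed to be available as a recombinant E. coli lysate; it is a catalyst, not a starting material.
- C7 keeps one spatial arrangement from 19 onwards. Its descriptor is S in 19–21 and becomes R in 22 only because chlorine at C5 raises the CIP rank of C6 above C8.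

**Route**

Step 1
Reactants: 1 (S)-2-methylbutan-1-ol
Product: 3 ethyl (2E,4S)-2,4-dimethylhex-2-enoate, via (S)-2-methylbutanal 2 (not isolated)
Conditions: TEMPO (10 mol%), PhI(OAc)2 (1.1 equiv), CH2Cl2, rt; then Ph3P=C(CH3)CO2Et (1.3 equiv), rt to 40 °C
Reagents that add atoms: ethyl 2-(triphenylphosphoranylidene)propanoate, CCOC(=O)C(C)=P(c1ccccc1)(c1ccccc1)c1ccccc1
Why: TEMPO/PhI(OAc)2 oxidation gives the α-branched aldehyde under non-basic conditions, and trapping it in the same flask by Wittig olefination with the stabilised α-methyl ylide should give the E-trisubstituted enoate without erosion of the chiral-pool stereocentre that becomes C13.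

Step 2
Reactants: 3 ethyl (2E,4S)-2,4-dimethylhex-2-enoate
Product: 4 (2E,4S)-2,4-dimethylhex-2-en-1-ol
Conditions: i-Bu2AlH (2.3 equiv), CH2Cl2, −78 to −20 °C; aq. KNaC4H4O6 work-up
Reagents that add atoms: none
Why: Hydride 1,2-reduction of the enoate by DIBAL-H gives the allylic alcohol and leaves the E-alkene and the remote stereocentre untouched.

Step 3
Reactants: 4 (2E,4S)-2,4-dimethylhex-2-en-1-ol
Product: 6 ethyl (2E,4E,6S)-4,6-dimethylocta-2,4-dienoate, via (2E,4S)-2,4-dimethylhex-2-enal 5 (not isolated)
Conditions: activated MnO2 (10 equiv), Ph3P=CHCO2Et (1.3 equiv), CH2Cl2, rt to reflux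
Reagents that add atoms: ethyl (triphenylphosphoranylidene)acetate, CCOC(=O)C=P(c1ccccc1)(c1ccccc1)c1ccccc1
Why: In this tandem oxidation–Wittig process MnO2 oxidises only the allylic alcohol and the stabilised ylide traps the volatile enal as it forms, which should give the 2E-dienoate under neutral conditions that cannot epimerise the γ-stereocentre.

Step 4
Reactants: 6 ethyl (2E,4E,6S)-4,6-dimethylocta-2,4-dienoate
Product: 7 (2E,4E,6S)-4,6-dimethylocta-2,4-dienoic acid
Conditions: LiOH·H2O (3 equiv), THF/MeOH/H2O, rt; 1 M HCl to pH 3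
Reagents that add atoms: lithium hydroxide, [Li+].[OH-]
Why: Plain ester saponification; the ε-hydrogen at the stereocentre is far too weakly acidic to be removed by aqueous hydroxide.

Step 5
Reactants: 7 (2E,4E,6S)-4,6-dimethylocta-2,4-dienoic acid; 8 trimethylsulfoxonium iodide
Product: 11 dimethylsulfoxonium (3E,5E,7S)-5,7-dimethyl-2-oxonona-3,5-dienylide, via acyl imidazole 9 (not isolated), via dimethylsulfoxonium methylide 10 (not isolated)
Conditions: 7, 1,1'-carbonyldiimidazole (1.2 equiv), THF, rt; added at 0 °C to the methylide from 8 (3 equiv) and KOtBu (3 equiv), THF, reflux 2 h; 0 °C to rt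
Reagents that add atoms: none
Why: Corey–Chaykovsky-type C-acylation of the methylide at the activated acyl imidazole carbonyl should outpace conjugate addition and the product is a stabilised ylide that is no longer a Michael acceptor, while the imidazolide, unlike an acid chloride, is not prone to vinylketene formation through the ε-hydrogen at the stereocentre.

Step 6
Reactants: 12 2,4-dihydroxy-3-methylbenzoic acid
Product: 13 methoxymethyl 2,4-bis(methoxymethoxy)-3-methylbenzoate
Conditions: NaH (3.6 equiv), MOMCl (3.6 equiv), DMF, 0 °C to rt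
Reagents that add atoms: chloromethyl methyl ether, COCCl
Why: Williamson-type O-alkylation of the carboxylate and both phenoxides, with NaH used so that the hydrogen-bonded ortho hydroxyl is also fully deprotonated and protected.

Step 7
Reactants: 13 methoxymethyl 2,4-bis(methoxymethoxy)-3-methylbenzoate
Product: 14 2,4-bis(methoxymethoxy)-3-methylbenzoic acid
Conditions: LiOH·H2O (3 equiv), THF/MeOH/H2O, 40 °C; 1 M HCl to pH 4 at 0 °C
Reagents that add atoms: lithium hydroxide, [Li+].[OH-]
Why: The methoxymethyl ester is saponified readily whereas aryl MOM ethers are inert to base, and cold acidification only to pH 4 should keep both acetals.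

Step 8
Reactants: 14 2,4-bis(methoxymethoxy)-3-methylbenzoic acid; 11 dimethylsulfoxonium (3E,5E,7S)-5,7-dimethyl-2-oxonona-3,5-dienylide
Product: 16 6,8-bis(methoxymethoxy)-7-methyl-3-[(1E,3E,5S)-3,5-dimethylhepta-1,3-dienyl]isochromen-1-one, via keto acid 15 (not isolated)
Conditions: [Cp*RhCl2]2 (5 mol%), AgSbF6 (20 mol%), NaOAc (1.0 equiv), 11 (1.5 equiv), ClCH2CH2Cl, 80 °C, N2
Reagents that add atoms: none
Why: The carboxylate of 14 binds cationic Cp* trivalent rhodium and acetate-assisted concerted metalation–deprotonation at the ortho C–H gives a five-membered rhodacycle; ylide 11 then binds through carbon, loses dimethyl sulfoxide to form a rhodium carbene, the aryl group migrates onto it (C4–C4a) and protodemetalation releases keto acid 15 without any change of oxidation level. The closest known reaction type is the Cp*Rh- or Ru(p-cymene)-catalysed carboxylate-directed annulation of benzoic acids with β-keto sulfoxonium ylides to 3-substituted isocoumarins. Ring B closes by 6-exo-trig addition of the carboxyl oxygen to the ketone carbonyl of 15 (O2–C3) followed by loss of water to the enol lactone. No stereocentre is formed, and C13 is remote from the reacting carbons. The step needs site selectivity, which the substrate secures because the carboxylate reaches only its two ortho carbons and one of them already bears the C8 oxygen, leaving the future C4a as the only candidate. It also needs the inner-sphere aryl transfer to beat carbene attack on the diene and direct O-alkylation of the acid, which the pre-formed rhodacycle favours, and the acetate buffer should keep the MOM acetals intact.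

Step 9
Reactants: 16 6,8-bis(methoxymethoxy)-7-methyl-3-[(1E,3E,5S)-3,5-dimethylhepta-1,3-dienyl]isochromen-1-one
Product: 18 2,4-dihydroxy-3-methyl-6-[(3E,5E,7S)-5,7-dimethyl-2-oxonona-3,5-dienyl]benzaldehyde, via lactol 17 (not isolated)
Conditions: i-Bu2AlH (1.15 equiv), CH2Cl2, −78 °C; MeOH quench; then 3 M aq. HCl, THF, rt to 40 °C; extraction from pH 5 buffer
Reagents that add atoms: none
Why: Partial DIBAL-H reduction of the lactone stops at the tetrahedral aluminate at −78 °C, and aqueous acid then hydrolyses both aryl MOM acetals while the lactol opens by ring–chain tautomerism to the keto aldehyde, which is stabilised by the hydrogen bond between the ortho hydroxyl and the formyl group.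

Step 10
Reactants: 18 2,4-dihydroxy-3-methyl-6-[(3E,5E,7S)-5,7-dimethyl-2-oxonona-3,5-dienyl]benzaldehyde
Product: 20 (7S)-7-hydroxy-7-methyl-3-[(1E,3E,5S)-3,5-dimethylhepta-1,3-dienyl]-6H-isochromene-6,8(7H)-dione, via dearomatised hydroxy dienone 19 (not isolated)
Conditions: flavin-dependent monooxygenase (recombinant E. coli lysate; enzyme identity fixed by a screen for the 7S product), NADP+ (cat.), D-glucose, glucose dehydrogenase, air, K2HPO4/KH2PO4 buffer pH 8.0, 5 vol% DMSO, 30 °C; EtOAc extraction, silica gel
Reagents that add atoms: dioxygen, O=O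
Why: Biocatalytic hydroxylative dearomatisation of a resorcinol aldehyde, in which the flavin hydroperoxide delivers electrophilic oxygen to the methyl-bearing carbon between the two phenolic oxygens from the face fixed by the active site (whichever member of this enzyme family is S-selective for 18 is taken), after which the side-chain ketone enol adds to the formyl group and water is lost to re-form the pyran.

Step 11
Reactants: 20 (7S)-7-hydroxy-7-methyl-3-[(1E,3E,5S)-3,5-dimethylhepta-1,3-dienyl]-6H-isochromene-6,8(7H)-dione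
Product: 21 (7S)-7-methyl-6,8-dioxo-3-[(1E,3E,5S)-3,5-dimethylhepta-1,3-dienyl]-7,8-dihydro-6H-isochromen-7-yl propanoate
Conditions: (EtCO)2O (2 equiv), Et3N (3 equiv), DMAP (20 mol%), CH2Cl2, 0 °C to rt
Reagents that add atoms: propanoic anhydride, CCC(=O)OC(=O)CC
Why: DMAP-catalysed acyl transfer esterifies the tertiary α-ketol without breaking any bond to C7, and only tertiary amines are present so that O2 of the pyran is not exchanged for nitrogen.

Step 12
Reactants: 21 (7S)-7-methyl-6,8-dioxo-3-[(1E,3E,5S)-3,5-dimethylhepta-1,3-dienyl]-7,8-dihydro-6H-isochromen-7-yl propanoate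
Product: 22 sclerketide B, (7R)-5-chloro-7-methyl-6,8-dioxo-3-[(1E,3E,5S)-3,5-dimethylhepta-1,3-dienyl]-7,8-dihydro-6H-isochromen-7-yl propanoate
Conditions: NCS (1.05 equiv), MeCN, 0 °C to rt, dark
Reagents that add atoms: N-chlorosuccinimide, O=C1CCC(=O)N1Cl
Why: Electrophilic chlorination with NCS should go to C5, the only CH that is both the vinylogous terminus of the O2–C3=C4–C4a=C5 dienol ether and α to the C6 carbonyl, whereas the side-chain diene is not activated by O2; C7 is not touched and only its descriptor changes.

**Compound list**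

1 | (S)-2-methylbutan-1-ol | CC[C@H](C)CO | starting material
2 | (S)-2-methylbutanal | CC[C@H](C)C=O | intermediate
3 | ethyl (2E,4S)-2,4-dimethylhex-2-enoate | CCOC(=O)/C(C)=C/[C@@H](C)CC | intermediate
4 | (2E,4S)-2,4-dimethylhex-2-en-1-ol | OC/C(C)=C/[C@@H](C)CC | intermediate
5 | (2E,4S)-2,4-dimethylhex-2-enal | O=C/C(C)=C/[C@@H](C)CC | intermediate
6 | ethyl (2E,4E,6S)-4,6-dimethylocta-2,4-dienoate | CCOC(=O)/C=C/C(C)=C/[C@@H](C)CC | intermediate
7 | (2E,4E,6S)-4,6-dimethylocta-2,4-dienoic acid | OC(=O)/C=C/C(C)=C/[C@@H](C)CC | intermediate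
8 | trimethylsulfoxonium iodide | C[S+](C)(C)=O.[I-] | starting material
9 | (2E,4E,6S)-1-(imidazol-1-yl)-4,6-dimethylocta-2,4-dien-1-one (acyl imidazole) | O=C(/C=C/C(C)=C/[C@@H](C)CC)n1ccnc1 | intermediate
10 | dimethylsulfoxonium methylide | CS(C)(=O)=C | intermediate
11 | dimethylsulfoxonium (3E,5E,7S)-5,7-dimethyl-2-oxonona-3,5-dienylide | CS(C)(=O)=CC(=O)/C=C/C(C)=C/[C@@H](C)CC | intermediate
12 | 2,4-dihydroxy-3-methylbenzoic acid | Cc1c(O)ccc(C(=O)O)c1O | starting material
13 | methoxymethyl 2,4-bis(methoxymethoxy)-3-methylbenzoate | COCOC(=O)c1ccc(OCOC)c(C)c1OCOC | intermediate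
14 | 2,4-bis(methoxymethoxy)-3-methylbenzoic acid | COCOc1ccc(C(=O)O)c(OCOC)c1C | intermediate
15 | 2,4-bis(methoxymethoxy)-3-methyl-6-[(3E,5E,7S)-5,7-dimethyl-2-oxonona-3,5-dienyl]benzoic acid (keto acid) | COCOc1cc(CC(=O)/C=C/C(C)=C/[C@@H](C)CC)c(C(=O)O)c(OCOC)c1C | intermediate
16 | 6,8-bis(methoxymethoxy)-7-methyl-3-[(1E,3E,5S)-3,5-dimethylhepta-1,3-dienyl]isochromen-1-one | COCOc1cc2cc(/C=C/C(C)=C/[C@@H](C)CC)oc(=O)c2c(OCOC)c1C | intermediate
17 | 6,8-bis(methoxymethoxy)-7-methyl-3-[(1E,3E,5S)-3,5-dimethylhepta-1,3-dienyl]-1H-isochromen-1-ol (lactol, both C1 epimers) | COCOc1cc2C=C(/C=C/C(C)=C/[C@@H](C)CC)OC(O)c2c(OCOC)c1C | intermediate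
18 | 2,4-dihydroxy-3-methyl-6-[(3E,5E,7S)-5,7-dimethyl-2-oxonona-3,5-dienyl]benzaldehyde | O=Cc1c(O)c(C)c(O)cc1CC(=O)/C=C/C(C)=C/[C@@H](C)CC | intermediate
19 | (5S)-4,5-dihydroxy-5-methyl-2-[(3E,5E,7S)-5,7-dimethyl-2-oxonona-3,5-dienyl]-6-oxocyclohexa-1,3-diene-1-carbaldehyde | O[C@]1(C)C(=O)C(C=O)=C(CC(=O)/C=C/C(C)=C/[C@@H](C)CC)C=C1O | intermediate
20 | (7S)-7-hydroxy-7-methyl-3-[(1E,3E,5S)-3,5-dimethylhepta-1,3-dienyl]-6H-isochromene-6,8(7H)-dione | O[C@]1(C)C(=O)C2=COC(/C=C/C(C)=C/[C@@H](C)CC)=CC2=CC1=O | intermediate
21 | (7S)-7-methyl-6,8-dioxo-3-[(1E,3E,5S)-3,5-dimethylhepta-1,3-dienyl]-7,8-dihydro-6H-isochromen-7-yl propanoate | CCC(=O)O[C@]1(C)C(=O)C2=COC(/C=C/C(C)=C/[C@@H](C)CC)=CC2=CC1=O | intermediate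
22 | sclerketide B, (7R)-5-chloro-7-methyl-6,8-dioxo-3-[(1E,3E,5S)-3,5-dimethylhepta-1,3-dienyl]-7,8-dihydro-6H-isochromen-7-yl propanoate | CCC(=O)O[C@]1(C)C(=O)C2=COC(/C=C/C(C)=C/[C@@H](C)CC)=CC2=C(Cl)C1=O | target

**Step count**

Total: 12 steps. Longest linear sequence: 10 steps (steps 1–5 and 8–12).

**Steps most likely to fail**

Step 8. The electron-rich, ortho-substituted acid may metalate slowly, so that the ylide is consumed instead by direct O-alkylation of the carboxylic acid or by carbene attack on its own diene; Lewis-acidic silver or rhodium cations may also strip a MOM group. The fallback sets out from 14 and returns at 16. Acid 14 is condensed with O-methylhydroxylamine hydrochloride (EDC·HCl, Et3N, CH2Cl2) to N-methoxy-2,4-bis(methoxymethoxy)-3-methylbenzamide F1. Its nitrogen-bound directing group forms the rhodacycle more readily than a carboxylate, and the known annulation of N-methoxybenzamides with β-keto sulfoxonium ylides ([Cp*RhCl2]2, AgSbF6, pivalic acid additive, ClCH2CH2Cl, 80–100 °C) then couples F1 with 11. The ortho-acylmethyl amide closes through the amide oxygen and expels O-methylhydroxylamine, giving 16.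

Step 9. The aluminate of this enol lactone may collapse already at −78 °C, exposing the aldehyde to a second hydride and over-reducing it, and formaldehyde released during MOM cleavage may alkylate the free C5 position. The fallback sets out from 16 and returns at 18. Lactone 16 is deliberately reduced past the aldehyde with i-Bu2AlH (3.5 equiv, CH2Cl2, −78 to 0 °C); once the lactone has opened, the side-chain carbonyl is held as its aluminium enolate, so work-up should give (3E,5E,7S)-1-[2-(hydroxymethyl)-3,5-bis(methoxymethoxy)-4-methylphenyl]-5,7-dimethylnona-3,5-dien-2-one F2. MnO2 (CH2Cl2, rt) oxidises the benzylic alcohol to 2,4-bis(methoxymethoxy)-3-methyl-6-[(3E,5E,7S)-5,7-dimethyl-2-oxonona-3,5-dienyl]benzaldehyde F3. Aqueous HCl in THF then removes the MOM groups in a separate, more dilute operation to give 18.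

Step 10. Conversion may stall at preparative loading because the lipophilic substrate is poorly soluble in buffer, or facial discrimination by the enzyme may be incomplete. The fallback sets out from 18 and returns at 20. Keto aldehyde 18 is cyclised with CF3CO2H in ClCH2CH2Cl to 6,8-dihydroxy-7-methyl-3-[(1E,3E,5S)-3,5-dimethylhepta-1,3-dienyl]isochromenylium trifluoroacetate F4. Oxidation of this 2-benzopyrylium salt at C7 with IBX and catalytic Bu4NI is known chemistry but has no facial control, so 20 would form together with its C7 epimer, (7R)-7-hydroxy-7-methyl-3-[(1E,3E,5S)-3,5-dimethylhepta-1,3-dienyl]-6H-isochromene-6,8(7H)-dione F5. The two diastereomers are separated by preparative HPLC on a polysaccharide chiral stationary phase, and 20 re-enters the route at step 11.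

**Further compounds**

F1 | step 8 | N-methoxy-2,4-bis(methoxymethoxy)-3-methylbenzamide | CONC(=O)c1ccc(OCOC)c(C)c1OCOC
F2 | step 9 | (3E,5E,7S)-1-[2-(hydroxymethyl)-3,5-bis(methoxymethoxy)-4-methylphenyl]-5,7-dimethylnona-3,5-dien-2-one | COCOc1cc(CC(=O)/C=C/C(C)=C/[C@@H](C)CC)c(CO)c(OCOC)c1C
F3 | step 9 | 2,4-bis(methoxymethoxy)-3-methyl-6-[(3E,5E,7S)-5,7-dimethyl-2-oxonona-3,5-dienyl]benzaldehyde | COCOc1cc(CC(=O)/C=C/C(C)=C/[C@@H](C)CC)c(C=O)c(OCOC)c1C
F4 | step 10 | 6,8-dihydroxy-7-methyl-3-[(1E,3E,5S)-3,5-dimethylhepta-1,3-dienyl]isochromenylium trifluoroacetate | Cc1c(O)cc2cc(/C=C/C(C)=C/[C@@H](C)CC)[o+]cc2c1O.[O-]C(=O)C(F)(F)F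
F5 | step 10 | (7R)-7-hydroxy-7-methyl-3-[(1E,3E,5S)-3,5-dimethylhepta-1,3-dienyl]-6H-isochromene-6,8(7H)-dione | O[C@@]1(C)C(=O)C2=COC(/C=C/C(C)=C/[C@@H](C)CC)=CC2=CC1=O
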